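You cannot keep the open intermediate away from the substrate that makes it, so the target peak depends on how the open intermediate divides.

    substrate + reagent → open intermediate (k1 = 0.026 M⁻¹ s⁻¹, Ea1 = 68.0 kJ mol⁻¹)
    open intermediate → target (k2 = 0.0013 s⁻¹, Ea2 = 117 kJ mol⁻¹)
    open intermediate + capture agent → trapped intermediate (k3 = 0.16 M⁻¹ s⁻¹, Ea3 = 51.0 kJ mol⁻¹)
    substrate + open intermediate → side product (k4 = 0.16 M⁻¹ s⁻¹, Ea4 = 77.0 kJ mol⁻¹)
    (constants at 80 °C)

the same everywhere: substrate 0.050 M; reagent 0.900 equiv; capture agent 1.00 mM; time 50 min

|  | temperature |
|---|---|
| zeta | 105 °C |
| theta | 80 °C |

- the flask that comes out highest in amount of target, in percent of the substrate charged, or "all alike" when all lie within 1.5 percentage points (zeta / theta / all alike)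
- target at the end, in percent of the substrate charged, zeta
- target at the end, in percent of the substrate charged, theta

- percentages count the substrate that a species holds: one side product counts as two
- the constants hold at 80 °C; other temperatures follow from the activation energies

- Make two approximations: let the open intermediate be used as fast as it is made, and hold the capture agent at its charge. You then need no clock to follow the target, since each open intermediate that goes to target costs one substrate and each that goes to side product costs two.
- The split hangs on the constant of the target step over that of the side-product step, a selectivity factor with the dimension of a concentration. Call it X, the crossover concentration, the c(substrate) at which open intermediate goes equally to both. In theta it is 8.12 mM. From theta to zeta the target step speeds up by a factor of 13.9, against 5.7 for the side-product step, so in zeta X is 20.0 mM.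
- The capture step adds the c(capture agent) times its constant over that of the side-product step, which gives B, 20.6 mM in zeta and 9.13 mM in theta; the addition in zeta is far smaller than X.
- Dividing the target's rate by the substrate's and integrating gives c(target) = 0.5 · X · ln[(2 c(substrate, start) + B) / (2 c(substrate, end) + B)]. With the substrate spent, this gives 35.4 % for zeta and 20.2 % for theta, both estimates under the two approximations and neither of them a bound.
- The weak link is that word "spent". The charge and that estimate for theta leave 15.0 mM of reagent in theta, which makes the lifetime of substrate against the first step 42.9 min, set against a run of 50 min. I let reagent fall by half of what substrate loses, and let substrate fall 3/2 times as fast as the first step alone, a middle value between its limits of one and two. That leaves 0.109 as the ratio c(substrate)/(c(substrate) + 2 × reagent left) in theta, so 3.65 mM of substrate remains. The target in theta comes down to 15.4 %.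
- The same step for zeta, with 11.2 mM of reagent left, gives 0.0370 mM of substrate, far below B. Zeta stays at 35.4 %, and I commit to zeta as the higher flask.
- The forecast names zeta, with 35.2 % for zeta and 17.4 % for theta, where “the reaction is unfinished”; its theta figure stands above mine.
- The run gives 36.8 % for zeta and 17.5 % for theta, so zeta is highest, and these lie 1.4 percentage points and 2.1 points above my figures. A neighbour of zeta charged with 0.20 M of substrate, capture agent still at 1.00 mM, keeps X at 20.0 mM but starts at 10.0 X rather than 2.50 X. With its substrate spent, the same formula gives 15.1 %. That neighbour ended with 0 % of its substrate left, target at 17.5 % and side product at 82.1 %.

The constants stand for no real mixture; no experiment stands behind them.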